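**Retrosynthetic overview**

1. Numbering along the SMILES: C1 (quaternary, bears CO2Me and CH3), C2, C3=C4, C5=C6, O7, C8 (acetal), C9, C10, C11, C12, C13 (quaternary), C14. Ring A = C9-C10-C11-C12-C13, ring B = C1-C2-C14-C13-C12, ring C = C2-C3-C4-C5-C13-C14, ring D = C5-C6-O7-C8-C9-C13.
2. Feature: rings A and B share the bond C12–C13 and form a bicyclo[3.3.0]octane. C13 is its angular quaternary carbon and C10 is a bare CH2 between C9 and C11. With a carbonyl on C10 and a double bond at C11=C12, ring A becomes the cyclopentenone of an intramolecular Pauson–Khand reaction.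
3. Disconnections: the C8–O acyl bond (lactol acylation); then O7–C8 of ring D (dienol lactone from a C8 acid and a C6 enal, the enal made from the C6 methyl group); then C12–C13, C9–C10 and C10–C11 in one step, back to CO and a dienyne that contains only ring C.
4. The dienyne comes from (R)-carvone, which supplies ring C, C2, C6, and C1 with its CH3 and carboxyl carbon. A bridged δ-lactone between C13–OH and the C1 carboxyl sets quaternary C1 by enolate hydroxymethylation (C12). C11 comes from the Ohira–Bestmann reagent and C9–C8 from triethyl phosphonoacetate.
5. Ring order: C (chiral pool), then B and A together (step 11), then D (step 18).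

Key step: step 11

Assumption: olefination of the 2-methylcyclohexenone 14 is taken to give the E alkylidene (C8 anti to C5), since the Z isomer suffers allylic 1,3-strain with the C6 methyl group; C9 therefore leaves step 11 in its more stable, non-target configuration, which keeps C8 and C6 apart while both are oxidised, and C9 is inverted when ring D closes in step 18.

**Step 1**
Reactants: 1 (R)-carvone
Product: 2 (−)-cis-carveol = (1R,5R)-2-methyl-5-(prop-1-en-2-yl)cyclohex-2-en-1-ol
Conditions: NaBH4, CeCl3·7H2O, MeOH, −78 to 0 °C
Reagents that add atoms: none
Why: Luche reduction: the cerium-modified borohydride attacks the enone carbonyl only in the 1,2 sense and along the axial trajectory of the half-chair with the isopropenyl group equatorial, which makes the C13 hydroxyl pseudo-equatorial and cis to the C2 side chain.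

**Step 2**
Reactants: 2 (−)-cis-carveol
Product: 4 (1R,5R)-5-(1-hydroxypropan-2-yl)-2-methylcyclohex-2-en-1-ol (both C1 epimers), via organoborane 3 (not isolated)
Conditions: 9-BBN-H (2.2 equiv), THF, 0 °C to rt; then NaOH aq, H2O2, 0 °C
Reagents that add atoms: hydrogen peroxide, OO
Why: Anti-Markovnikov hydroboration–oxidation: after the hydroxyl group has consumed one equivalent, 9-BBN-H adds to the 1,1-disubstituted isopropenyl alkene much faster than to the trisubstituted ring alkene and puts boron on the terminal carbon, and the mixture of C1 epimers does not matter because C1 is planarised in step 4.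

**Step 3**
Reactants: 4 diol
Product: 6 (1R,5R)-4,8-dimethyl-2-oxabicyclo[3.3.1]non-7-en-3-one (both C1 epimers), via lactol 5 (not isolated)
Conditions: TEMPO (cat.), PhI(OAc)2 (2.5 equiv), CH2Cl2, rt
Reagents that add atoms: none
Why: Oxoammonium-mediated oxidative lactonisation of a 1,5-diol: the unhindered primary alcohol is oxidised first, the aldehyde is caught by the cis C13 hydroxyl as the bridged lactol 5, and the lactol is oxidised faster than the flanked secondary allylic alcohol.

**Step 4**
Reactants: 6 bridged lactone; 7 formaldehyde (monomer, cracked from paraformaldehyde)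
Product: 9 (1R,4R,5R)-4-(hydroxymethyl)-4,8-dimethyl-2-oxabicyclo[3.3.1]non-7-en-3-one, via lithium enolate 8 (not isolated)
Conditions: LiN(i-Pr)2, THF, −78 °C; then CH2O (gas), −78 to −20 °C; AcOH quench
Reagents that add atoms: formaldehyde, C=O
Why: Aldol reaction of a lactone enolate with formaldehyde: in the 2-oxabicyclo[3.3.1]nonene the face of the C1 enolate carbon that looks into the cage is blocked by C3 (axial on the neighbouring C2) and by the C4=C5 bridge, so C12 enters from outside, anti to C3, and because the methyl group was there first this order of bond formation gives the (R) configuration of C1 found in the target.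

**Step 5**
Reactants: 9 hydroxymethyl lactone
Product: 10 (1R,4R,5R)-4,8-dimethyl-3-oxo-2-oxabicyclo[3.3.1]non-7-ene-4-carbaldehyde
Conditions: Dess–Martin periodinane, CH2Cl2, 0 °C to rt
Reagents that add atoms: none
Why: Dess–Martin oxidation of a neopentyl primary alcohol under neutral conditions, which avoids retro-aldol loss of formaldehyde and gives a non-enolisable aldehyde.

**Step 6**
Reactants: 10 formyl lactone; 11 dimethyl (1-diazo-2-oxopropyl)phosphonate
Product: 13 methyl (2R)-2-[(1R,5R)-5-hydroxy-4-methylcyclohex-3-en-1-yl]-2-methylbut-3-ynoate, via ethynyl lactone 12 (not isolated)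
Conditions: 11, K2CO3, MeOH, 0 °C to rt
Reagents that add atoms: dimethyl (1-diazo-2-oxopropyl)phosphonate, CC(=O)C(=[N+]=[N-])P(=O)(OC)OC; methanol, CO
Why: Ohira–Bestmann homologation (methanolysis of 11 gives the diazomethylphosphonate anion, which adds to the aldehyde faster than methoxide can deformylate it and then loses phosphate and N2) turns C12 into the alkyne carbon and brings in C11 without touching quaternary C1, and the same K2CO3/MeOH medium then opens the bridged allylic lactone by transesterification, driven by the solvent excess and by release of the diaxial bridge.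

**Step 7**
Reactants: 13 hydroxy ester
Product: 14 methyl (2R)-2-methyl-2-[(1R)-4-methyl-5-oxocyclohex-3-en-1-yl]but-3-ynoate
Conditions: Dess–Martin periodinane, CH2Cl2, 0 °C
Reagents that add atoms: none
Why: Dess–Martin oxidation of the secondary allylic alcohol regenerates the carvone-type enone, makes the lactone opening irreversible and leaves alkyne and ester untouched.

**Step 8**
Reactants: 14 enone; 15 triethyl phosphonoacetate
Product: 16 methyl (2R)-2-[(1R,5E)-5-(2-ethoxy-2-oxoethylidene)-4-methylcyclohex-3-en-1-yl]-2-methylbut-3-ynoate
Conditions: 15, NaH, THF, 0 to 65 °C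
Reagents that add atoms: triethyl phosphonoacetate, CCOC(=O)CP(=O)(OCC)OCC
Why: Horner–Wadsworth–Emmons olefination of a cyclohexenone in the 1,2 sense: the ester group settles anti to C5 (E) because in the Z isomer it would be pressed against the C6 methyl group by allylic 1,3-strain, and the phosphonate anion is too weak a base to disturb the terminal alkyne.

**Step 9**
Reactants: 16 dienoate
Product: 17 methyl (2R)-2-[(1R,5E)-5-(2-hydroxyethylidene)-4-methylcyclohex-3-en-1-yl]-2-methylbut-3-ynoate
Conditions: i-Bu2AlH (2.1 equiv), CH2Cl2, −78 °C; then potassium sodium tartrate aq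
Reagents that add atoms: none
Why: Chemoselective i-Bu2AlH reduction: the exposed dienoate ester is reduced to the allylic alcohol at −78 °C whereas the methyl ester sits on quaternary C1 next to a ring carbon and is shielded like a pivalate.

**Step 10**
Reactants: 17 allylic alcohol
Product: 18 methyl (2R)-2-[(1R,5E)-5-(2-{[tert-butyl(dimethyl)silyl]oxy}ethylidene)-4-methylcyclohex-3-en-1-yl]-2-methylbut-3-ynoate
Conditions: TBSCl, imidazole, CH2Cl2, rt
Reagents that add atoms: tert-butyl(chloro)dimethylsilane, CC(C)(C)[Si](C)(C)Cl
Why: Standard silylation of a primary allylic alcohol, which keeps the oxygen from binding rhodium and prevents allylic alcohol isomerisation in the key step.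

**Step 11**
Reactants: 18 dienyne ester; 19 carbon monoxide
Product: 20 tricyclic enone (rings A B C closed; C10 ketone; C11=C12; C4=C5 kept; C8H2OTBS on C9 on the C14 face of ring A)
Conditions: [RhCl(CO)2]2 (10 mol %), CO (1 atm), toluene (0.02 M), 100 °C
Reagents that add atoms: carbon monoxide, [C-]#[O+]
Why: Monovalent rhodium binds the alkyne C11≡C12 and the exocyclic alkene C13=C9, oxidative cyclisation gives a rhodacyclopentene that already contains the bond C12–C13, CO inserts into a Rh–C bond and reductive elimination ties C11 and C9 to the new carbonyl carbon C10. The closest known reaction type is the [RhCl(CO)2]2-catalysed intramolecular Pauson–Khand reaction of 1,6-enynes, including its dienyl variant and cases in which an exocyclic or 1,1-disubstituted alkene ends as an angular quaternary carbon. Ring B closes through the three-atom tether C1–C2–C14 (5-exo with respect to the alkene) as the two-carbon bridge of a bicyclo[3.2.1]octene, and ring A is the cyclopentenone assembled by the [2+2+1] union itself. C13 is controlled by C2, because the propargylic arm, axial at little cost since both 1,3-positions C4 and C13 are sp2, can reach only the lobe of C13 on its own face of ring C; C9 follows from suprafacial addition to the E alkene, which places C8 on the C14 face of ring A, the more stable and deliberately provisional arrangement. The step needs site selectivity between C13=C9 and C4=C5, both three atoms from the alkyne: the exocyclic alkene runs nearly parallel to the alkyne axis, whereas a metallacycle across the endocyclic C4=C5 would demand a torsion near a right angle around a C12–C4 bond, and the ring-locked transoid diene cannot serve as a four-carbon partner. Carbonylation has to outrun β-hydride loss from C8 in the rhodacycle, which the CO atmosphere and the conjugation of C13=C9 with C4=C5 (a better π-acceptor alkene) are expected to secure.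

**Step 12**
Reactants: 20 tricyclic enone
Product: 21 tricyclic ketone (C12–H on the C5 face; rings A and B cis-fused; C10 ketone)
Conditions: [(Ph3P)CuH]6, H2O (degassed), toluene, rt to 40 °C
Reagents that add atoms: none
Why: Copper hydride conjugate reduction, chemoselective for the enone over the isolated C4=C5 alkene and the ester: hydride can be delivered to C12 only on the face that carries C5, since this alone gives the cis-fused bicyclo[3.3.0]octane (C11 exo on the bicyclo[3.2.1]octene), while attack from the other face, which is also screened by the exo methyl group on C1, would lead to a trans-fused diquinane.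

**Step 13**
Reactants: 21 tricyclic ketone
Product: 22 C10 tosylhydrazone of 21
Conditions: TsNHNH2, EtOH, 50 °C
Reagents that add atoms: 4-methylbenzenesulfonohydrazide, Cc1ccc(cc1)S(=O)(=O)NN
Why: Condensation of a cyclopentanone with tosylhydrazide; C9 may equilibrate here but already has its more stable configuration, with C8 away from the C6 methyl group.

**Step 14**
Reactants: 22 tosylhydrazone
Product: 24 tricyclic silyl ether with C10 as CH2, via N-boryl hydrazide 23 (not isolated)
Conditions: catecholborane, CHCl3, −10 °C; then NaOAc·3H2O, reflux
Reagents that add atoms: none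
Why: Caglioti-type deoxygenation in its catecholborane form: hydroboration of the C=N bond, acetate-induced loss of sulfinate and extrusion of N2 from the diazene leave C10 as CH2 under conditions that spare ester, silyl ether and alkene.

**Step 15**
Reactants: 24 silyl ether
Product: 25 primary alcohol (C8–OH; 9-epi series)
Conditions: HF·pyridine, THF, 0 °C to rt
Reagents that add atoms: none
Why: Fluoride cleavage of a primary silyl ether under mildly acidic conditions that leave the ester and the alkene alone.

**Step 16**
Reactants: 25 primary alcohol
Product: 26 C8 carboxylic acid (9-epi series)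
Conditions: TEMPO (cat.), PhI(OAc)2 (2.5 equiv), MeCN–H2O, rt
Reagents that add atoms: water, O
Why: TEMPO/PhI(OAc)2 oxidation in aqueous acetonitrile takes the primary alcohol through the aldehyde hydrate to the acid without touching the trisubstituted alkene, and it is done before C6 is oxidised so that no second aldehyde is present.

**Step 17**
Reactants: 26 acid
Product: 27 enal acid (C6 aldehyde conjugated with C4=C5; C8 acid; 9-epi series)
Conditions: SeO2, 1,4-dioxane, 80 °C
Reagents that add atoms: selenium dioxide, O=[Se]=O
Why: Allylic oxidation with SeO2 (ene reaction then [2,3]-shift) takes place at the more substituted alkene terminus C5, whose only hydrogen-bearing allylic carbon is the methyl group C6 because C13 is quaternary, as in the oxidation of pinene to myrtenal, and the 9-epi carboxyl group points away from C6 and cannot trap the intermediate allylic alcohol as a lactone.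

**Step 18**
Reactants: 27 enal acid
Product: 30 tetracyclic dienol δ-lactone (ring D closed; C3=C4–C5=C6–O7–C8(=O); C9 in target configuration), via acid chloride 28 (not isolated), via ketene 29 (not isolated)
Conditions: Me2C=C(Cl)NMe2, CH2Cl2, 0 °C; then Et3N, DMAP (cat.), toluene (0.005 M), 80 °C
Reagents that add atoms: none
Why: Proposed new method: the acid chloride 28 of the 9-epi acid cannot reach the C6 aldehyde, but Et3N/DMAP should dehydrochlorinate it reversibly to ketene 29 (planar C9), whose central carbon C8 is attacked in the ketene plane by the enal oxygen held next to it by C13–C5, the resulting acyloxy-allyl cation loses its now very acidic γ-proton at C3, and the ester enolate is protonated at C9 from the open C14 face, the only course that gives a cis A/D fusion, so that ring D (six-membered, new bond O7–C8), the C3=C4–C5=C6 dienol and the target configuration of C9 arise together; the closest known reaction types are the enol lactonisation of δ-formyl acids, the formation of dienol esters from γ-enolisable enals with acylating agents and amine bases, and the epimerisation of α-branched acid chlorides through ketenes.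

**Step 19**
Reactants: 30 dienol lactone
Product: 31 dienol lactol (C8–OH; interconverting anomers, the equatorial one drawn)
Conditions: i-Bu2AlH (1.05 equiv), CH2Cl2, −78 °C; then potassium sodium tartrate aq; used at once
Reagents that add atoms: none
Why: Half-reduction of an enol δ-lactone to the enol lactol with one equivalent of i-Bu2AlH at low temperature, as in the reduction of nepetalactone to nepetalactol: the dienol ester carbonyl is far more electrophilic than the shielded methyl ester on C1, and having kept C8 at the acid level until now guarantees that C6 is the enol carbon and C8 the acetal carbon.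

**Step 20**
Reactants: 31 dienol lactol; 32 3-methylbutanoyl chloride
Product: 33 CNP0315847.1 (target)
Conditions: 32, pyridine, DMAP (cat.), CH2Cl2, −20 to 0 °C
Reagents that add atoms: 3-methylbutanoyl chloride, CC(C)CC(Cl)=O
Why: Acylation of an iridoid-type lactol: the anomers interconvert through the ring-opened form, and the hydroxyl that is equatorial on the half-chair of ring D, cis to H9 on the convex face and away from the pseudo-axial C12, is both the more stable and the faster acylated, which sets C8 with H8 and H9 trans-diaxial as in the target.

**Compound list**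

1 | (R)-carvone | CC1=CC[C@H](CC1=O)C(C)=C | starting material
2 | (−)-cis-carveol | CC1=CC[C@H](C[C@H]1O)C(C)=C | intermediate
3 | organoborane (B-alkyl-9-BBN, C13 O-borinate) | CC1=CC[C@H](C[C@H]1OB1C2CCCC1CCC2)C(C)CB1C2CCCC1CCC2 | intermediate
4 | diol, both C1 epimers | CC1=CC[C@H](C[C@H]1O)C(C)CO | intermediate
5 | bridged lactol | CC1=CC[C@@H]2C[C@H]1OC(O)C2C | intermediate
6 | bridged δ-lactone, both C1 epimers | CC1=CC[C@@H]2C[C@H]1OC(=O)C2C | intermediate
7 | formaldehyde | C=O | starting material
8 | lithium enolate of 6 | [Li+].CC1=CC[C@@H]2C[C@H]1OC([O-])=C2C | intermediate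
9 | hydroxymethyl lactone (C1 quaternary, R) | CC1=CC[C@@H]2C[C@H]1OC(=O)[C@@]2(C)CO | intermediate
10 | formyl lactone | CC1=CC[C@@H]2C[C@H]1OC(=O)[C@@]2(C)C=O | intermediate
11 | dimethyl (1-diazo-2-oxopropyl)phosphonate | CC(=O)C(=[N+]=[N-])P(=O)(OC)OC | starting material
12 | ethynyl lactone | CC1=CC[C@@H]2C[C@H]1OC(=O)[C@@]2(C)C#C | intermediate
13 | alkynyl hydroxy ester | C#C[C@](C)(C(=O)OC)[C@@H]1CC=C(C)[C@H](O)C1 | intermediate
14 | alkynyl enone ester | C#C[C@](C)(C(=O)OC)[C@@H]1CC=C(C)C(=O)C1 | intermediate
15 | triethyl phosphonoacetate | CCOC(=O)CP(=O)(OCC)OCC | starting material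
16 | (E)-dienoate | C#C[C@](C)(C(=O)OC)[C@@H]1CC=C(C)/C(=C/C(=O)OCC)C1 | intermediate
17 | (E)-dienyl alcohol | C#C[C@](C)(C(=O)OC)[C@@H]1CC=C(C)/C(=C/CO)C1 | intermediate
18 | dienyne ester, Pauson–Khand precursor | C#C[C@](C)(C(=O)OC)[C@@H]1CC=C(C)/C(=C/CO[Si](C)(C)C(C)(C)C)C1 | intermediate
19 | carbon monoxide | [C-]#[O+] | starting material
20 | tricyclic enone, Pauson–Khand product | COC(=O)[C@@]1(C)C2=CC(=O)[C@H](CO[Si](C)(C)C(C)(C)C)[C@]23C[C@H]1CC=C3C | intermediate
21 | tricyclic ketone | COC(=O)[C@@]1(C)[C@@H]2CC(=O)[C@H](CO[Si](C)(C)C(C)(C)C)[C@]23C[C@H]1CC=C3C | intermediate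
22 | tosylhydrazone | COC(=O)[C@@]1(C)[C@@H]2CC(=NNS(=O)(=O)c4ccc(C)cc4)[C@H](CO[Si](C)(C)C(C)(C)C)[C@]23C[C@H]1CC=C3C | intermediate
23 | N-boryl hydrazide | COC(=O)[C@@]1(C)[C@@H]2CC(N(NS(=O)(=O)c4ccc(C)cc4)B4Oc5ccccc5O4)[C@H](CO[Si](C)(C)C(C)(C)C)[C@]23C[C@H]1CC=C3C | intermediate
24 | deoxygenated silyl ether | COC(=O)[C@@]1(C)[C@@H]2CC[C@H](CO[Si](C)(C)C(C)(C)C)[C@]23C[C@H]1CC=C3C | intermediate
25 | primary alcohol | COC(=O)[C@@]1(C)[C@@H]2CC[C@H](CO)[C@]23C[C@H]1CC=C3C | intermediate
26 | C8 acid, 9-epi | COC(=O)[C@@]1(C)[C@@H]2CC[C@H](C(=O)O)[C@]23C[C@H]1CC=C3C | intermediate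
27 | enal acid, 9-epi | COC(=O)[C@@]1(C)[C@@H]2CC[C@H](C(=O)O)[C@]23C[C@H]1CC=C3C=O | intermediate
28 | acid chloride | COC(=O)[C@@]1(C)[C@@H]2CC[C@H](C(=O)Cl)[C@]23C[C@H]1CC=C3C=O | intermediate
29 | ketene | COC(=O)[C@@]1(C)[C@@H]2CCC(=C=O)[C@]23C[C@H]1CC=C3C=O | intermediate
30 | dienol δ-lactone | COC(=O)[C@]1(C)[C@@H]2C=CC3=COC(=O)[C@@H]4CC[C@@H]1[C@]34C2 | intermediate
31 | dienol lactol | COC(=O)[C@]1(C)[C@@H]2C=CC3=CO[C@@H](O)[C@@H]4CC[C@@H]1[C@]34C2 | intermediate
32 | 3-methylbutanoyl chloride | CC(C)CC(Cl)=O | starting material
33 | CNP0315847.1 | COC(=O)[C@]1(C)[C@@H]2C=CC3=CO[C@@H](OC(=O)CC(C)C)[C@@H]4CC[C@@H]1[C@]34C2 | target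

**Step count**

Total step count: 20. Longest linear sequence: 20 steps from (R)-carvone. The precursor 18 is reached in 10 steps.

**Steps most likely to fail**

1. **Step 18 (Proposed new method).**
   - What may go wrong: dehydrochlorination at the hindered C9–H may be slow, and ketene dimerisation or intermolecular O-acylation may outrun ring closure.
   - Fallback with known chemistry, from 26 back to 30: the inversion of C9 and the ring closure are separated. Acid 26 is deprotonated twice with LiN(i-Pr)2 to the dilithium enediolate F1. Kinetic protonation with 2,6-di-tert-butyl-4-methylphenol at −78 °C on the open C14 face (the C6 methyl group screens the other face) should give the C9-inverted acid F2, the less stable epimer, as is usual for exocyclic enolates. To stop the C6 alcohol formed during allylic oxidation from lactonising, this acid is masked with tert-butyl 2,2,2-trichloroacetimidate (BF3·OEt2 cat.) as the tert-butyl ester F3. SeO2 in dioxane then gives the enal ester F4, and CF3CO2H frees the enal acid F5. Classical enol lactonisation (Ac2O, NaOAc, 100 °C), now between groups held side by side, closes ring D to 30.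

2. **Step 11 (key step).**
   - What may go wrong: sluggish oxidative cyclisation at a trisubstituted alkene, cycloisomerisation through β-hydride loss from C8, and oligomerisation of the terminal alkyne.
   - Fallback, same disconnection with a slimmer alkene, from 14 back to 20: Wittig methylenation (Ph3P=CH2, THF) gives the methylidene dienyne F6. Its 1,1-disubstituted alkene is the best-precedented partner for an angular quaternary carbon. The same Rh/CO conditions (or Co2(CO)8 followed by an amine N-oxide) should give the C8-free tricyclic enone F7. LiN(i-Pr)2 can remove a proton only from C9, because C1 and C13 are quaternary, giving the cross-conjugated lithium dienolate F8. Formaldehyde adds on the open C14 face to give the hydroxymethyl enone F9, and silylation with TBSCl gives 20.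

3. **Step 12.**
   - What may go wrong: hydrocupration may not occur because C12 lies between two quaternary carbons, and a slow reaction leaves room for 1,2-reduction.
   - Fallback, from 20 back to 21: electron transfer replaces delivery of a metal hydride. Li in NH3/THF with one equivalent of t-BuOH at −78 °C reduces the enone to its radical anion. Only a proton then has to reach C12, and it gives the more stable cis ring fusion. The product is the lithium enolate F10, which NH4Cl protonates to 21. Titrated lithium and a short contact time protect the hindered methyl ester.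

**Further compounds**

F1 | step 18 | dilithium enediolate of 26 | [Li+].[Li+].COC(=O)[C@@]1(C)[C@@H]2CCC(=C([O-])[O-])[C@]23C[C@H]1CC=C3C
F2 | step 18 | C9-inverted acid | COC(=O)[C@@]1(C)[C@@H]2CC[C@@H](C(=O)O)[C@]23C[C@H]1CC=C3C
F3 | step 18 | tert-butyl ester | COC(=O)[C@@]1(C)[C@@H]2CC[C@@H](C(=O)OC(C)(C)C)[C@]23C[C@H]1CC=C3C
F4 | step 18 | enal ester | COC(=O)[C@@]1(C)[C@@H]2CC[C@@H](C(=O)OC(C)(C)C)[C@]23C[C@H]1CC=C3C=O
F5 | step 18 | enal acid of target C9 configuration | COC(=O)[C@@]1(C)[C@@H]2CC[C@@H](C(=O)O)[C@]23C[C@H]1CC=C3C=O
F6 | step 11 | methylidene dienyne | C#C[C@](C)(C(=O)OC)[C@@H]1CC=C(C)C(=C)C1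
F7 | step 11 | C8-free tricyclic enone | COC(=O)[C@@]1(C)C2=CC(=O)C[C@]23C[C@H]1CC=C3C
F8 | step 11 | cross-conjugated lithium dienolate | [Li+].COC(=O)[C@@]1(C)C2=CC([O-])=C[C@]23C[C@H]1CC=C3C
F9 | step 11 | hydroxymethyl enone | COC(=O)[C@@]1(C)C2=CC(=O)[C@H](CO)[C@]23C[C@H]1CC=C3C
F10 | step 12 | lithium enolate of 21 | [Li+].COC(=O)[C@@]1(C)[C@@H]2C=C([O-])[C@H](CO[Si](C)(C)C(C)(C)C)[C@]23C[C@H]1CC=C3C
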